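Target numbering: C1 is the aryl carbinol, C2 the neighbouring methine, C3–C5 the allyl arm ending at the second aryl ring. C2 carries the CH2O carbon and C3, and C4 can stand at the aldehyde level, so the C1 oxygen, C1, C2, C3 and C4 map onto a 2-ethoxyoxolane grown from an (S)-1-arylallyl alcohol. The route rests on cutting C2–C3: one haloacetal radical closure forms that bond, the oxolane ring, the C2 stereocentre (trans to aryl) and, by nitroxide capture, the C–O bond at the CH2O carbon. The precursor is the mixed ethyl iodoacetal of (S)-1-(3,4-dimethoxyphenyl)prop-2-en-1-ol; iodine, not bromine, lets halogen abstraction outpace stannyl–nitroxide coupling.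

Key step: step 4

Remark: the acetal carbon is carried as both epimers because steps 5 and 7 destroy it, and any 4,5-cis isomer from step 4 is removed by chromatography at 15 or 16.

Step 1
Reactants: 1 veratraldehyde (3,4-dimethoxybenzaldehyde); 2 vinylmagnesium bromide
Product: 3 rac-1-(3,4-dimethoxyphenyl)prop-2-en-1-ol
Conditions: 2 (1.2 equiv), THF, 0 °C; then sat. aq NH4Cl
Reagents that add atoms: none
Why: Grignard 1,2-addition of a vinyl nucleophile to an aromatic aldehyde is reliable, and the carbinol centre, formed racemic here, is resolved in step 2.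

Step 2
Reactants: 3 rac-1-(3,4-dimethoxyphenyl)prop-2-en-1-ol
Product: 4 (1S)-1-(3,4-dimethoxyphenyl)prop-2-en-1-ol
Conditions: immobilised Candida antarctica lipase B, vinyl acetate (3 equiv), MTBE, 30 °C; stopped just past half conversion
Reagents that add atoms: none
Why: Lipase-catalysed kinetic resolution by transesterification should acetylate the R alcohol (aryl as the large group, vinyl as the medium group) and leave the S alcohol, which fixes C1 of the target under neutral conditions that spare the ionisable aryl allyl carbinol.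

Step 3
Reactants: 4 (1S)-1-(3,4-dimethoxyphenyl)prop-2-en-1-ol; 5 ethyl vinyl ether
Product: 6 4-[(1S)-1-(1-ethoxy-2-iodoethoxy)prop-2-enyl]-1,2-dimethoxybenzene (iodoacetal; both acetal epimers)
Conditions: 5 (3 equiv), NIS (1.2 equiv), CH2Cl2, −40 → 0 °C, dark
Reagents that add atoms: N-iodosuccinimide, O=C1CCC(=O)N1I
Why: Haloacetalisation (iodoalkoxylation of an enol ether): NIS iodinates the enol ether and the alcohol captures the oxocarbenium ion, so the carbinol C–O bond is untouched, the S centre is retained and the acetal centre forms as both epimers.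

Step 4
Reactants: 6 iodoacetal 4-[(1S)-1-(1-ethoxy-2-iodoethoxy)prop-2-enyl]-1,2-dimethoxybenzene; 7 TEMPO (2,2,6,6-tetramethylpiperidin-1-oxyl)
Product: 10 (4R,5S)-5-(3,4-dimethoxyphenyl)-2-ethoxy-4-[(2,2,6,6-tetramethylpiperidin-1-yl)oxymethyl]oxolane (4,5-trans; both acetal epimers), via acyclic primary radical 8 (not isolated), via cyclised primary radical 9 (not isolated)
Conditions: Bu3SnH (2.5 equiv) and 7 (3 equiv), separate slow syringe-pump additions, degassed PhH (0.02 M), 70 °C
Reagents that add atoms: none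
Why: Bu3SnH and the nitroxide generate Bu3Sn radicals that abstract iodine from 6 to give radical 8, which adds to the inner vinyl carbon to give radical 9, and 9 couples with 7 at oxygen; this is a Ueno–Stork haloacetal radical cyclisation run under the known tin hydride–nitroxide trapping protocol. The oxolane ring (C1 oxygen, C1, C2, C3, C4 of the target) closes 5-exo-trig through a chair-like transition state. The new stereocentre (oxolane C4, target C2) is set by the existing S carbinol centre: the aryl group on the allylic carbon sits pseudo-equatorial, so the CH2 branch forms trans to it, which is 4R in 10 and matches the target; both acetal epimers can adopt such a chair, with OEt pseudo-axial in one and pseudo-equatorial in the other. The step needs ring closure before capture of 8, and capture of 9 before hydrogen transfer from tin; the fast closure of a 2-alkoxy-3-oxahex-5-enyl radical, the absence of any unimolecular outlet for 9 and the slow feeding of both 7 and Bu3SnH should secure this order. Iodide lets halogen abstraction compete with stannyl–nitroxide coupling at low nitroxide concentration, and the neutral medium spares the ionisable aryl allyl ether.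

Step 5
Reactants: 10 (4R,5S)-5-(3,4-dimethoxyphenyl)-2-ethoxy-4-[(2,2,6,6-tetramethylpiperidin-1-yl)oxymethyl]oxolane
Product: 11 (4R,5S)-5-(3,4-dimethoxyphenyl)-4-[(2,2,6,6-tetramethylpiperidin-1-yl)oxymethyl]oxolan-2-ol (lactol; both anomers)
Conditions: 0.5 M aq HCl, THF, 0 °C → rt
Reagents that add atoms: water, O
Why: Acid-catalysed acetal hydrolysis through the ring oxocarbenium ion, which forms far more easily than a benzylic cation at C5, so the alkoxyamine (only protonated) and both stereocentres should survive.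

Step 6
Reactants: 12 3,4-dimethoxybenzyl bromide (4-(bromomethyl)-1,2-dimethoxybenzene)
Product: 13 diethyl (3,4-dimethoxybenzyl)phosphonate
Conditions: P(OEt)3 (neat, 1.5 equiv), 130 °C
Reagents that add atoms: triethyl phosphite, CCOP(OCC)OCC
Why: Michaelis–Arbuzov reaction of a reactive benzylic bromide, driven by loss of volatile bromoethane.

Step 7
Reactants: 11 lactol (4R,5S)-5-(3,4-dimethoxyphenyl)-4-[(2,2,6,6-tetramethylpiperidin-1-yl)oxymethyl]oxolan-2-ol; 13 diethyl (3,4-dimethoxybenzyl)phosphonate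
Product: 15 (1S,2R,4E)-1,5-bis(3,4-dimethoxyphenyl)-2-[(2,2,6,6-tetramethylpiperidin-1-yl)oxymethyl]pent-4-en-1-ol, via open-chain hydroxy aldehyde 14 (not isolated)
Conditions: 13 (3 equiv), KOtBu (3 equiv), THF, 0 → 45 °C; then H2O
Reagents that add atoms: none
Why: Horner–Wadsworth–Emmons olefination of a lactol through its open form 14: one equivalent of phosphonate anion deprotonates the lactol, another adds to the aldehyde, and the aryl-stabilised adduct equilibrates and eliminates to the E-styrene while ring opening frees the C1 hydroxyl; no stereocentre is alpha to the carbonyl, so C1 and C2 are kept.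

Step 8
Reactants: 15 (1S,2R,4E)-1,5-bis(3,4-dimethoxyphenyl)-2-[(2,2,6,6-tetramethylpiperidin-1-yl)oxymethyl]pent-4-en-1-ol
Product: 16 (1S,2R,4E)-1,5-bis(3,4-dimethoxyphenyl)-2-(hydroxymethyl)pent-4-en-1-ol
Conditions: Zn dust, AcOH/THF/H2O (3:1:1), 60 °C
Reagents that add atoms: none
Why: Reductive cleavage of the alkoxyamine N–O bond by zinc in acetic acid is the standard unmasking of TEMPO ethers and should leave the styrene, the aryl ethers and both stereocentres alone.

Step 9
Reactants: 17 crotonaldehyde ((E)-but-2-enal)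
Product: 18 (Z)-2-iodobut-2-enal
Conditions: I2, K2CO3, DMAP (cat.), THF/H2O (1:1), rt
Reagents that add atoms: iodine, II
Why: alpha-Iodination of an enal by amine conjugate addition, iodination of the enolate and elimination, which should give the isomer with methyl trans to the formyl group and therefore cis to iodine.

Step 10
Reactants: 18 (Z)-2-iodobut-2-enal
Product: 19 (Z)-2-iodobut-2-en-1-ol
Conditions: NaBH4, MeOH, 0 °C
Reagents that add atoms: none
Why: Borohydride 1,2-reduction of the aldehyde leaves the alkene geometry untouched.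

Step 11
Reactants: 19 (Z)-2-iodobut-2-en-1-ol
Product: 20 tert-butyl{[(Z)-2-iodobut-2-enyl]oxy}dimethylsilane
Conditions: TBSCl, imidazole, CH2Cl2, 0 °C → rt
Reagents that add atoms: tert-butyldimethylsilyl chloride, CC(C)(C)[Si](C)(C)Cl
Why: Standard silylation of a primary alcohol.

Step 12
Reactants: 20 tert-butyl{[(Z)-2-iodobut-2-enyl]oxy}dimethylsilane
Product: 22 (Z)-2-[(tert-butyldimethylsilyloxy)methyl]but-2-enoic acid, via vinyllithium 21 (not isolated)
Conditions: t-BuLi (2.1 equiv), Et2O, −78 °C; CO2; then cold 1 M aq HCl to pH 3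
Reagents that add atoms: carbon dioxide, O=C=O
Why: Iodine–lithium exchange on a vinyl iodide and carboxylation of the configurationally stable vinyllithium at −78 °C proceed with retention, so the carboxyl group takes the place of iodine cis to methyl and the Z acid should result.

Step 13
Reactants: 16 (1S,2R,4E)-1,5-bis(3,4-dimethoxyphenyl)-2-(hydroxymethyl)pent-4-en-1-ol; 22 (Z)-2-[(tert-butyldimethylsilyloxy)methyl]but-2-enoic acid
Product: 23 [(2R,4E)-5-(3,4-dimethoxyphenyl)-2-[(S)-(3,4-dimethoxyphenyl)(hydroxy)methyl]pent-4-enyl] (Z)-2-[(tert-butyldimethylsilyloxy)methyl]but-2-enoate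
Conditions: 22 (1.1 equiv), PPh3 (1.2 equiv), DIAD (1.2 equiv, added last, dropwise), THF, −20 → 0 °C
Reagents that add atoms: none
Why: Mitsunobu esterification should activate the unhindered primary hydroxyl in preference to the hindered benzylic one and let the carboxylate displace it at CH2, so the acid is never made an acylating agent, its Z alkene cannot isomerise and no stereocentre is touched.

Step 14
Reactants: 23 [(2R,4E)-5-(3,4-dimethoxyphenyl)-2-[(S)-(3,4-dimethoxyphenyl)(hydroxy)methyl]pent-4-enyl] (Z)-2-[(tert-butyldimethylsilyloxy)methyl]but-2-enoate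
Product: 24 [(2R,4E)-5-(3,4-dimethoxyphenyl)-2-[(S)-(3,4-dimethoxyphenyl)(hydroxy)methyl]pent-4-enyl] (Z)-2-(hydroxymethyl)but-2-enoate (CNP0417076.1)
Conditions: HF·pyridine, THF/pyridine, 0 °C → rt
Reagents that add atoms: none
Why: Fluoride cleavage of the primary silyl ether under buffered, weakly acidic conditions should avoid base-induced acyl migration to the C1 hydroxyl and isomerisation of the Z ester.

Compound list
1 | veratraldehyde (3,4-dimethoxybenzaldehyde) | COc1ccc(C=O)cc1OC | starting material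
2 | vinylmagnesium bromide | C=C[Mg]Br | starting material
3 | rac-1-(3,4-dimethoxyphenyl)prop-2-en-1-ol | C=CC(O)c1ccc(OC)c(OC)c1 | intermediate
4 | (1S)-1-(3,4-dimethoxyphenyl)prop-2-en-1-ol | C=C[C@H](O)c1ccc(OC)c(OC)c1 | intermediate
5 | ethyl vinyl ether (ethoxyethene) | C=COCC | starting material
6 | 4-[(1S)-1-(1-ethoxy-2-iodoethoxy)prop-2-enyl]-1,2-dimethoxybenzene (both acetal epimers) | C=C[C@H](OC(CI)OCC)c1ccc(OC)c(OC)c1 | intermediate
7 | TEMPO (2,2,6,6-tetramethylpiperidin-1-oxyl) | CC1(C)CCCC(C)(C)N1[O] | starting material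
8 | 2-[(1S)-1-(3,4-dimethoxyphenyl)prop-2-enyloxy]-2-ethoxyethyl radical (acyclic primary radical) | C=C[C@H](OC([CH2])OCC)c1ccc(OC)c(OC)c1 | intermediate
9 | [(5S)-5-(3,4-dimethoxyphenyl)-2-ethoxyoxolan-4-yl]methyl radical, CH2 trans to aryl (cyclised primary radical) | CCOC1C[C@H]([CH2])[C@@H](c2ccc(OC)c(OC)c2)O1 | intermediate
10 | (4R,5S)-5-(3,4-dimethoxyphenyl)-2-ethoxy-4-[(2,2,6,6-tetramethylpiperidin-1-yl)oxymethyl]oxolane (4,5-trans; both acetal epimers) | CCOC1C[C@H](CON2C(C)(C)CCCC2(C)C)[C@@H](c2ccc(OC)c(OC)c2)O1 | intermediate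
11 | (4R,5S)-5-(3,4-dimethoxyphenyl)-4-[(2,2,6,6-tetramethylpiperidin-1-yl)oxymethyl]oxolan-2-ol (both anomers) | OC1C[C@H](CON2C(C)(C)CCCC2(C)C)[C@@H](c2ccc(OC)c(OC)c2)O1 | intermediate
12 | 3,4-dimethoxybenzyl bromide (4-(bromomethyl)-1,2-dimethoxybenzene) | COc1ccc(CBr)cc1OC | starting material
13 | diethyl (3,4-dimethoxybenzyl)phosphonate | CCOP(=O)(Cc1ccc(OC)c(OC)c1)OCC | intermediate
14 | (3R,4S)-4-(3,4-dimethoxyphenyl)-4-hydroxy-3-[(2,2,6,6-tetramethylpiperidin-1-yl)oxymethyl]butanal (open form of 11) | O=CC[C@H](CON1C(C)(C)CCCC1(C)C)[C@H](O)c1ccc(OC)c(OC)c1 | intermediate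
15 | (1S,2R,4E)-1,5-bis(3,4-dimethoxyphenyl)-2-[(2,2,6,6-tetramethylpiperidin-1-yl)oxymethyl]pent-4-en-1-ol | COc1ccc(/C=C/C[C@H](CON2C(C)(C)CCCC2(C)C)[C@H](O)c2ccc(OC)c(OC)c2)cc1OC | intermediate
16 | (1S,2R,4E)-1,5-bis(3,4-dimethoxyphenyl)-2-(hydroxymethyl)pent-4-en-1-ol | COc1ccc(/C=C/C[C@H](CO)[C@H](O)c2ccc(OC)c(OC)c2)cc1OC | intermediate
17 | crotonaldehyde ((E)-but-2-enal) | C/C=C/C=O | starting material
18 | (Z)-2-iodobut-2-enal | C/C=C(/C=O)I | intermediate
19 | (Z)-2-iodobut-2-en-1-ol | C/C=C(/CO)I | intermediate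
20 | tert-butyl{[(Z)-2-iodobut-2-enyl]oxy}dimethylsilane | C/C=C(/CO[Si](C)(C)C(C)(C)C)I | intermediate
21 | [(E)-1-(tert-butyldimethylsilyloxy)but-2-en-2-yl]lithium (lithium cis to methyl) | C/C=C(/CO[Si](C)(C)C(C)(C)C)[Li] | intermediate
22 | (Z)-2-[(tert-butyldimethylsilyloxy)methyl]but-2-enoic acid | C/C=C(/CO[Si](C)(C)C(C)(C)C)C(=O)O | intermediate
23 | [(2R,4E)-5-(3,4-dimethoxyphenyl)-2-[(S)-(3,4-dimethoxyphenyl)(hydroxy)methyl]pent-4-enyl] (Z)-2-[(tert-butyldimethylsilyloxy)methyl]but-2-enoate | C/C=C(/CO[Si](C)(C)C(C)(C)C)C(=O)OC[C@@H](C/C=C/c1ccc(OC)c(OC)c1)[C@H](O)c1ccc(OC)c(OC)c1 | intermediate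
24 | [(2R,4E)-5-(3,4-dimethoxyphenyl)-2-[(S)-(3,4-dimethoxyphenyl)(hydroxy)methyl]pent-4-enyl] (Z)-2-(hydroxymethyl)but-2-enoate | C/C=C(/CO)C(=O)OC[C@@H](C/C=C/c1ccc(OC)c(OC)c1)[C@H](O)c1ccc(OC)c(OC)c1 | target

Total step count: 14. Longest linear sequence: 9 steps (steps 1, 2, 3, 4, 5, 7, 8, 13, 14).

Steps most likely to fail

Step 4. The nitroxide may capture radical 8 before the ring has closed, or tin hydride may reduce radical 9, so that ring closure and C–O bond formation do not happen together. The fallback sets out from 6 and uses dioxygen as the trap in an oxygenative radical cyclisation (Bu3SnH, stream of dry air, PhMe, 0 °C), where the dissolved oxygen stays low and the tin hydride reduces the hydroperoxide. This should give [(2S,3R)-2-(3,4-dimethoxyphenyl)-5-ethoxyoxolan-3-yl]methanol F1. Hydrolysis with 0.5 M aq HCl in THF then gives (4R,5S)-5-(3,4-dimethoxyphenyl)-4-(hydroxymethyl)oxolan-2-ol F2. Horner–Wadsworth–Emmons reaction of F2 with 13 (4 equiv each of 13 and KOtBu, THF) should give diol 16 directly, where the route is rejoined; step 8 is then not needed.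

Step 7. The lactolate may open only sluggishly and the oxido phosphonate adduct may be slow to eliminate, so conversion stalls or E selectivity erodes. The fallback sets out from 11 with a Wittig methylenation (Ph3PCH3Br, KOtBu, THF, 0 °C → rt) to (1S,2R)-1-(3,4-dimethoxyphenyl)-2-[(2,2,6,6-tetramethylpiperidin-1-yl)oxymethyl]pent-4-en-1-ol F3. Cross-metathesis of F3 with commercial 3,4-dimethoxystyrene (second-generation Grubbs catalyst RuCl2(=CHPh)(PCy3)(H2IMes), CH2Cl2, 40 °C) should then give the E-styrene 15, where the route is rejoined.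

Step 13. Site selectivity may be lost: the electron-rich benzylic hydroxyl may be activated, leading to ionisation, esterification with inversion at C1 or oxetane closure. The fallback sets out from 15 and masks that hydroxyl first (TBSOTf, 2,6-lutidine, CH2Cl2, −78 °C) as (1S,2R,4E)-1-(tert-butyldimethylsilyloxy)-1,5-bis(3,4-dimethoxyphenyl)-2-[(2,2,6,6-tetramethylpiperidin-1-yl)oxymethyl]pent-4-ene F4. Zn/AcOH cleavage of the N–O bond gives (2R,4E)-2-[(S)-(tert-butyldimethylsilyloxy)(3,4-dimethoxyphenyl)methyl]-5-(3,4-dimethoxyphenyl)pent-4-en-1-ol F5. Mitsunobu esterification of this single free hydroxyl with 22 gives [(2R,4E)-2-[(S)-(tert-butyldimethylsilyloxy)(3,4-dimethoxyphenyl)methyl]-5-(3,4-dimethoxyphenyl)pent-4-enyl] (Z)-2-[(tert-butyldimethylsilyloxy)methyl]but-2-enoate F6. HF·pyridine then removes both silyl groups and the route is rejoined at 24.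

Further compounds
F1 | step 4 | [(2S,3R)-2-(3,4-dimethoxyphenyl)-5-ethoxyoxolan-3-yl]methanol (both acetal epimers) | CCOC1C[C@H](CO)[C@@H](c2ccc(OC)c(OC)c2)O1
F2 | step 4 | (4R,5S)-5-(3,4-dimethoxyphenyl)-4-(hydroxymethyl)oxolan-2-ol (both anomers) | OC1C[C@H](CO)[C@@H](c2ccc(OC)c(OC)c2)O1
F3 | step 7 | (1S,2R)-1-(3,4-dimethoxyphenyl)-2-[(2,2,6,6-tetramethylpiperidin-1-yl)oxymethyl]pent-4-en-1-ol | C=CC[C@H](CON1C(C)(C)CCCC1(C)C)[C@H](O)c1ccc(OC)c(OC)c1
F4 | step 13 | (1S,2R,4E)-1-(tert-butyldimethylsilyloxy)-1,5-bis(3,4-dimethoxyphenyl)-2-[(2,2,6,6-tetramethylpiperidin-1-yl)oxymethyl]pent-4-ene | COc1ccc(/C=C/C[C@H](CON2C(C)(C)CCCC2(C)C)[C@H](O[Si](C)(C)C(C)(C)C)c2ccc(OC)c(OC)c2)cc1OC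
F5 | step 13 | (2R,4E)-2-[(S)-(tert-butyldimethylsilyloxy)(3,4-dimethoxyphenyl)methyl]-5-(3,4-dimethoxyphenyl)pent-4-en-1-ol | COc1ccc(/C=C/C[C@H](CO)[C@H](O[Si](C)(C)C(C)(C)C)c2ccc(OC)c(OC)c2)cc1OC
F6 | step 13 | [(2R,4E)-2-[(S)-(tert-butyldimethylsilyloxy)(3,4-dimethoxyphenyl)methyl]-5-(3,4-dimethoxyphenyl)pent-4-enyl] (Z)-2-[(tert-butyldimethylsilyloxy)methyl]but-2-enoate | C/C=C(/CO[Si](C)(C)C(C)(C)C)C(=O)OC[C@@H](C/C=C/c1ccc(OC)c(OC)c1)[C@H](O[Si](C)(C)C(C)(C)C)c1ccc(OC)c(OC)c1
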